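Assumption: the target is read as the ester of the primary alcohol of tyrosol with unbranched tetracontanoic acid (40 carbons, counting the carbonyl carbon as C1), the phenol being free. A carboxylate salt that is only the product before acidic work-up is not numbered separately.

## Analysis of the target

The target is the ester between the primary alcohol of tyrosol, 2-(4-hydroxyphenyl)ethanol, and tetracontanoic acid. An unbranched, saturated C40 acyl chain (C1 the ester carbonyl, C40 the terminal methyl) is bound through oxygen to the CH2CH2 arm of a para-disubstituted benzene ring whose phenolic OH stays free. The benzene ring is the only ring, and there is no stereocentre and no double-bond geometry, so nothing has to be controlled stereochemically. The sensitive groups are the ester, which forbids strong base, hydride and organometallic reagents once it is in place, and the free phenol, which competes as a nucleophile in any acylation. The real difficulty is the chain: a single-homologue C40 acid is not a bulk chemical, neighbouring homologues cannot be separated in practice, and long alkyl intermediates are waxy, sparingly soluble and invisible to UV detection. The chain length therefore has to be fixed by an unambiguous C–C bond formation between pure shorter pieces. A second, smaller task is to acylate the aliphatic hydroxyl of tyrosol and not the phenolic one. The strategy rests on carrying four consecutive methylenes, C15 to C18, as the four carbons of a thiophene ring in which sulfur bridges C15 and C18. The two ring carbons next to sulfur are the reactive ones, so C18 can be bonded to C19 of a docosyl group and C15 to the acyl carbon C14 of a C14 diacid derivative; hydrogenolysis of the two C–S bonds then returns plain (CH2)4, and the count is 22 + 4 + 14 = 40.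

## Retrosynthetic reasoning

**Ester C–O bond.** The target 15 is cut between the alkyl oxygen and C1 into tetracontanoic acid 13 and tyrosol 14. This is the only heteroatom link, 14 is a cheap commodity, and making the ester last keeps the phenol and the base-labile ester out of every earlier step. The forward reaction has to acylate the aliphatic OH of 14 and leave the phenol alone; equilibrium acid catalysis does this, because phenols are not esterified by carboxylic acids under such conditions.

**The two C–S bonds.** In 13 the carbons C15 to C18 are redrawn as an aromatic ring by inserting sulfur between C15 and C18, which gives 14-(5-docosylthiophen-2-yl)tetradecanoic acid 12. The cut is placed there because it turns a featureless alkane segment into a heterocycle with two reactive positions exactly at the ends of the segment. The forward reaction is hydrogenolysis of both C–S bonds with saturation of the four ring carbons; the carboxylic acid and the saturated chains are not touched by it.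

**Oxidation level at C14 and C1.** Acid 12 is traced back to methyl 14-(5-docosylthiophen-2-yl)-14-oxotetradecanoate 9. The ketone at C14 is what allows the neighbouring C14–C15 bond to be made by acylation, and the methyl ester is the form in which the far carboxyl survives that acylation. Forward, the ester is first hydrolysed to carboxylate 10, the ketone is converted into hydrazone 11 and the hydrazone is decomposed under Wolff–Kishner conditions. This is done before the sulfur is removed, because the aryl ketone is reduced most cleanly while it is still conjugated to the ring.

**C14–C15 bond (the key disconnection).** Keto ester 9 is cut between the ketone carbon and the ring into 2-docosylthiophene 4 and methyl 14-chloro-14-oxotetradecanoate 8. The cut is placed here because it divides C40 into a 26-carbon and a 14-carbon piece that both derive from single-homologue commodity chemicals, and because the acyl carbon carries the natural electrophilic polarity for attack on the electron-rich ring. The forward reaction must acylate only the free position next to sulfur, stop after one acylation and leave the distant methyl ester unchanged.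

**C18–C19 bond.** Alkylthiophene 4 is cut between the ring and the chain into thiophene 1 and 1-bromodocosane 2, joined through 2-thienyllithium 3. The alkyl group is introduced before the acyl group for two reasons: the organolithium step then meets no carbonyl group, and the alkyl substituent activates the ring for the later acylation and directs it to the remaining position next to sulfur.

**Differentiating the ends of the C14 diacid.** Acid chloride 8 comes from 14-methoxy-14-oxotetradecanoic acid 7, this from dimethyl tetradecanedioate 6 by hydrolysis of one ester group, and 6 from tetradecanedioic acid 5. The detour through the diester is chosen because the half-hydrolysis can be stopped by precipitation of the half-ester salt, which a direct mono-esterification cannot offer.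

## Alternatives that were turned down

Alternative 1: The benzene ring of 15 is taken apart, so that the aromatic ring derives from the aldehyde 4-oxobutyl tetracontanoate A2 and methyl vinyl ketone A3. In the forward key step the enamine of A2 adds through its alpha carbon to A3, and the methyl ketone then condenses with the aldehyde (Michael–aldol annulation of the Robinson type). This forms two C–C bonds and the six-membered ring of racemic 2-(4-oxocyclohex-2-en-1-yl)ethyl tetracontanoate A1, which must still be dehydrogenated to the phenol. In its favour, the annulation is dependable for 4-substituted cyclohexenones. It is also stronger than the chosen route on one point: the phenolic OH does not exist when the ester is made, so the alcohol-versus-phenol question never arises. Against it, the ring it constructs is the one part of 15 that is available cheaply as 14. The acid 13 must still be prepared in full to reach A2, so the whole chain synthesis remains and several steps are added (making A2 from 13, annulation, aromatisation). The stereocentre of A1 is created only to be destroyed, and an oxidative aromatisation would have to be run on a waxy substrate. It spends its key step where the target poses no problem; the chosen route answers the selectivity question through the inertness of phenols under equilibrium acid catalysis and puts its bond formation on the chain.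

Alternative 2: The C12–C13 bond of the chain is cut, and C1 to C12 are carried as a twelve-membered carbocycle. In the forward key step the enamine 4-(cyclododec-1-en-1-yl)morpholine A5 is C-acylated by octacosanoyl chloride A6, and hydrolysis of the iminium salt gives the cyclic 1,3-diketone 2-octacosanoylcyclododecanone A4 (racemic, enolisable); no new ring closes. Base-induced retro-Claisen opening would give 13-oxotetracontanoic acid A7, and Wolff–Kishner reduction then 13. In its favour, twelve carbons are added in one operation, no sulfur and no stoichiometric nickel are needed, and 13 would be reached in about four steps. On step economy and waste it is stronger than the chosen route. Against it, A6 requires a pure C28 acid, which is far less accessible as a single homologue than the C22 bromide 2 and the C14 diacid 5. The enamine of a twelve-membered ketone forms and acylates sluggishly, and O-acylation competes. The retro-Claisen cleavage has no ring strain to direct it, so attack at the exocyclic carbonyl, which merely returns the starting ketone and the C28 acid, competes with ring opening. Every intermediate is an aliphatic wax without a chromophore. The chosen strategy offers instead commodity building blocks, a junction whose regiochemistry is dictated by the heterocycle, and aromatic, UV-active, crystallisable intermediates (4, 9, 12) until the desulfurisation.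

Alternative 3: The C19–C20 bond is cut homolytically. In the forward key step docosanoic acid A9 and 20-methoxy-20-oxoicosanoic acid A10 are co-electrolysed at a Pt anode (crossed Kolbe electrolysis). Both carboxylates lose CO2, and the C21 and C19 primary radicals combine to methyl tetracontanoate A8; no ring closes. In its favour, the whole C40 skeleton is made in a single operation from two acids, which makes it the shortest of all the approaches, and on step count it clearly beats the chosen route. Against it, radical pairing is statistical: each radical also couples with itself, and disproportionation and over-oxidation to cations add alkenes and ethers, so A8 can only be one component of a mixture of waxes of similar solubility. Long-chain carboxylates dissolve poorly in the alcoholic electrolyte, and the products coat the anode. A10 is itself a half-ester that must be made by desymmetrising a C20 diacid, the same problem as 5 to 7 but on a costlier material. The chosen strategy offers a polar, two-electron bond formation between 4 and 8 in a one-to-one ratio at a defined carbon, giving a single product 9 that is easy to separate from both precursors.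

Key step: step 5

## Route

Step 1
Reactants: 1 thiophene; 2 1-bromodocosane
Product: 4 2-docosylthiophene, via 2-thienyllithium 3 (not isolated)
Conditions: thiophene (1.5 equiv), n-BuLi (1.4 equiv), THF, −20 → 0 °C; then 2 (1.0 equiv) in THF, 0 → 50 °C; aq. NH4Cl
Reagents that add atoms: none
Why: n-BuLi removes the most acidic ring proton, the one next to sulfur, and the resulting unhindered aryllithium displaces bromide from the primary alkyl bromide (SN2 alkylation of a lithiated heteroarene). The excess of the volatile thiophene component ensures that the waxy bromide, the impurity that is hard to remove, is consumed.

Step 2
Reactants: 5 tetradecanedioic acid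
Product: 6 dimethyl tetradecanedioate
Conditions: MeOH (solvent), H2SO4 (cat.), reflux
Reagents that add atoms: methanol, CO
Why: Fischer esterification, driven to the diester by methanol as solvent; the diester is a low-melting, easily purified solid.

Step 3
Reactants: 6 dimethyl tetradecanedioate
Product: 7 14-methoxy-14-oxotetradecanoic acid
Conditions: Ba(OH)2 (0.5 equiv), MeOH, rt; precipitated barium salt filtered off; then 2 M HCl, Et2O
Reagents that add atoms: barium hydroxide Ba(OH)2, [Ba+2].[OH-].[OH-]
Why: Half-saponification of a symmetrical diester: the barium salt of the half-ester is insoluble in methanol and separates as it forms, which withdraws it from a second hydrolysis. Unchanged 6 stays in the filtrate and can be recycled.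

Step 4
Reactants: 7 14-methoxy-14-oxotetradecanoic acid
Product: 8 methyl 14-chloro-14-oxotetradecanoate
Conditions: (COCl)2 (1.5 equiv), DMF (cat.), CH2Cl2, 0 °C → rt; evaporate, use crude
Reagents that add atoms: oxalyl chloride, ClC(=O)C(=O)Cl
Why: Acid chloride formation through the chloroiminium species generated from DMF; the methyl ester is inert and all by-products are gases, so 8 can be used without purification.

Step 5
Reactants: 4 2-docosylthiophene; 8 methyl 14-chloro-14-oxotetradecanoate
Product: 9 methyl 14-(5-docosylthiophen-2-yl)-14-oxotetradecanoate
Conditions: SnCl4 (1.1 equiv, added last), CH2Cl2, 0 °C → rt; then ice/2 M HCl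
Reagents that add atoms: none
Why: This is a Friedel–Crafts acylation of a thiophene; the closest known reaction type is the SnCl4-promoted acylation of 2-alkylthiophenes with omega-alkoxycarbonyl acyl chlorides. SnCl4 ionises 8 to an acylium ion (or its tight complex), which attacks the free ring carbon next to sulfur of 4. The sigma complex formed there is delocalised over sulfur and over the alkyl-bearing ring carbon, whereas attack at a beta carbon gives a less stabilised cation, so the intrinsic alpha preference is reinforced by the docosyl donor. Loss of the proton restores aromaticity and creates the C14–C15 bond; no ring closes and no stereocentre is formed. The ketone formed binds SnCl4 and deactivates the ring, which stops a second acylation and is the reason a full equivalent of the Lewis acid is used. The methyl ester, twelve methylenes away and a weak Lewis base, remains unchanged. SnCl4 is chosen over stronger Lewis acids because it does not resinify thiophenes, and adding it last to the mixture of 4 and 8 prevents the thiophene from meeting free Lewis acid in the absence of the acylating agent. The product is polar, UV-active and crystallisable, so it is readily separated from unreacted 4 and from hydrolysed 8.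

Step 6
Reactants: 9 methyl 14-(5-docosylthiophen-2-yl)-14-oxotetradecanoate
Product: 12 14-(5-docosylthiophen-2-yl)tetradecanoic acid, via potassium 14-(5-docosylthiophen-2-yl)-14-oxotetradecanoate 10 (not isolated), via potassium 14-(5-docosylthiophen-2-yl)-14-hydrazinylidenetetradecanoate 11 (not isolated)
Conditions: KOH (6 equiv), diethylene glycol, 120 °C; then N2H4·H2O (5 equiv), 130 °C, then distil to 195–200 °C; then 2 M HCl
Reagents that add atoms: potassium hydroxide KOH, [K+].[OH-]
Why: Saponification first converts the ester into the carboxylate, so that hydrazine meets only the ketone and no acyl hydrazide forms. Wolff–Kishner reduction in the Huang-Minlon variant (hydrazone formation, base-mediated tautomerisation, loss of N2) then turns C14 into a methylene. 2-Acylthiophenes are standard substrates, and the ring and the alkyl chains are inert to hot alkali.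

Step 7
Reactants: 12 14-(5-docosylthiophen-2-yl)tetradecanoic acid
Product: 13 tetracontanoic acid
Conditions: Raney Ni (W-2, large excess), H2 (1 atm), EtOH/toluene, reflux; hot filtration; hot dilute HCl wash
Reagents that add atoms: none
Why: Reductive desulfurisation with Raney Ni: both C–S bonds are cleaved on the hydrogen-laden metal surface and the resulting four-carbon unsaturated unit is hydrogenated, so C15 to C18 become four methylenes and sulfur stays on the metal as NiS. The carboxylic acid and the saturated chains are untouched, and hot toluene keeps the C40 acid in solution for the filtration.

Step 8
Reactants: 13 tetracontanoic acid; 14 tyrosol, 2-(4-hydroxyphenyl)ethanol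
Product: 15 2-(4-hydroxyphenyl)ethyl tetracontanoate (target)
Conditions: 14 (3 equiv), p-TsOH·H2O (0.1 equiv), toluene, reflux, Dean–Stark trap
Reagents that add atoms: none
Why: Acid-catalysed (Fischer) esterification with azeotropic removal of water; carboxylic acids do not acylate phenols under these equilibrium conditions, so only the primary alcohol reacts. The excess of water-soluble 14 drives the conversion and is washed out afterwards, and refluxing toluene dissolves 13.

## Compound list

1 | thiophene | c1ccsc1 | starting material
2 | 1-bromodocosane | CCCCCCCCCCCCCCCCCCCCCCBr | starting material
3 | 2-thienyllithium | [Li]c1cccs1 | intermediate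
4 | 2-docosylthiophene | CCCCCCCCCCCCCCCCCCCCCCc1cccs1 | intermediate
5 | tetradecanedioic acid | OC(=O)CCCCCCCCCCCCC(=O)O | starting material
6 | dimethyl tetradecanedioate | COC(=O)CCCCCCCCCCCCC(=O)OC | intermediate
7 | 14-methoxy-14-oxotetradecanoic acid | COC(=O)CCCCCCCCCCCCC(=O)O | intermediate
8 | methyl 14-chloro-14-oxotetradecanoate | COC(=O)CCCCCCCCCCCCC(=O)Cl | intermediate
9 | methyl 14-(5-docosylthiophen-2-yl)-14-oxotetradecanoate | CCCCCCCCCCCCCCCCCCCCCCc1ccc(s1)C(=O)CCCCCCCCCCCCC(=O)OC | intermediate
10 | potassium 14-(5-docosylthiophen-2-yl)-14-oxotetradecanoate | CCCCCCCCCCCCCCCCCCCCCCc1ccc(s1)C(=O)CCCCCCCCCCCCC(=O)[O-].[K+] | intermediate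
11 | potassium 14-(5-docosylthiophen-2-yl)-14-hydrazinylidenetetradecanoate | CCCCCCCCCCCCCCCCCCCCCCc1ccc(s1)C(=NN)CCCCCCCCCCCCC(=O)[O-].[K+] | intermediate
12 | 14-(5-docosylthiophen-2-yl)tetradecanoic acid | CCCCCCCCCCCCCCCCCCCCCCc1ccc(s1)CCCCCCCCCCCCCC(=O)O | intermediate
13 | tetracontanoic acid | CCCCCCCCCCCCCCCCCCCCCCCCCCCCCCCCCCCCCCCC(=O)O | intermediate
14 | tyrosol, 2-(4-hydroxyphenyl)ethanol | OCCc1ccc(O)cc1 | starting material
15 | 2-(4-hydroxyphenyl)ethyl tetracontanoate | CCCCCCCCCCCCCCCCCCCCCCCCCCCCCCCCCCCCCCCC(=O)OCCc1ccc(O)cc1 | target

## Step count and least certain steps

Total: 8 steps. Longest linear sequence: 7 steps (steps 2, 3, 4, 5, 6, 7, 8, from tetradecanedioic acid 5); the thiophene branch joins after one step.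

**Step 5 (key step).** The most likely failure is acid-induced oligomerisation of the electron-rich alkylthiophene before it is acylated. The acylation may also stall because the waxy substrate and the SnCl4–ketone complex come out of solution at low temperature, and a small share of attack at a beta carbon would contaminate the product. Fallback, from 4 and 8 back to 9 without any Lewis acid: 4 is lithiated at its free position next to sulfur with n-BuLi in THF to give (5-docosylthiophen-2-yl)lithium F1. This is transmetalated with ZnCl2 to chloro(5-docosylthiophen-2-yl)zinc F2, which is coupled with acid chloride 8 under Pd(PPh3)4 catalysis (Negishi-type acylation). The arylzinc adds neither to the methyl ester nor to the ketone formed, and the site of bond formation is fixed by the lithiation; the route is rejoined at 9.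

**Step 1.** The SN2 displacement on the long-chain bromide may be slow, with competing E2 elimination. Unreacted bromide and alkene are non-polar and tend to crystallise together with 4. Fallback, from 1 back to 4 by the same acylation–reduction logic as the main route: thiophene 1 is acylated with docosanoyl chloride F3 and SnCl4 to give 1-(thiophen-2-yl)docosan-1-one F4, a polar crystalline ketone that is easy to purify. Wolff–Kishner reduction of F4 through its hydrazone, 1-(thiophen-2-yl)docosan-1-one hydrazone F5, then gives 4.

**Step 7.** Hydrogenolysis or saturation may be incomplete if the nickel is poor in hydrogen, and the sparingly soluble C40 acid may be held on the metal as its nickel carboxylate, which causes loss of material. Fallback, from 12 back to 13 through neutral esters: 12 is esterified (MeOH, H2SO4) to methyl 14-(5-docosylthiophen-2-yl)tetradecanoate F6. This is desulfurised with Raney Ni in hot EtOH/toluene, followed by a short hydrogenation over Pd/C to remove any residual unsaturation, giving methyl tetracontanoate F7, which does not bind to the metal. Saponification with KOH and acidification return 13.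

**Step 8.** The equilibrium may stall if 13 or the product crystallises from the medium, acid may promote self-etherification of 14, and the phenol may be partly acylated on prolonged heating. Fallback, from 13 to 15 with the phenol protected: 13 is converted with SOCl2 into tetracontanoyl chloride F8. This acylates commercially available 2-[4-(benzyloxy)phenyl]ethanol F9 (pyridine, DMAP cat., warm toluene) to give 2-[4-(benzyloxy)phenyl]ethyl tetracontanoate F10. Hydrogenolysis of the benzyl ether (H2, Pd/C, warm THF/EtOAc) then gives 15; the ester is stable to these conditions.

## Further compounds

F1 | step 5 | (5-docosylthiophen-2-yl)lithium | [Li]c1ccc(CCCCCCCCCCCCCCCCCCCCCC)s1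
F2 | step 5 | chloro(5-docosylthiophen-2-yl)zinc | Cl[Zn]c1ccc(CCCCCCCCCCCCCCCCCCCCCC)s1
F3 | step 1 | docosanoyl chloride | CCCCCCCCCCCCCCCCCCCCCC(=O)Cl
F4 | step 1 | 1-(thiophen-2-yl)docosan-1-one | CCCCCCCCCCCCCCCCCCCCCC(=O)c1cccs1
F5 | step 1 | 1-(thiophen-2-yl)docosan-1-one hydrazone | CCCCCCCCCCCCCCCCCCCCCC(=NN)c1cccs1
F6 | step 7 | methyl 14-(5-docosylthiophen-2-yl)tetradecanoate | CCCCCCCCCCCCCCCCCCCCCCc1ccc(s1)CCCCCCCCCCCCCC(=O)OC
F7 | step 7 | methyl tetracontanoate | CCCCCCCCCCCCCCCCCCCCCCCCCCCCCCCCCCCCCCCC(=O)OC
F8 | step 8 | tetracontanoyl chloride | CCCCCCCCCCCCCCCCCCCCCCCCCCCCCCCCCCCCCCCC(=O)Cl
F9 | step 8 | 2-[4-(benzyloxy)phenyl]ethanol | OCCc1ccc(OCc2ccccc2)cc1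
F10 | step 8 | 2-[4-(benzyloxy)phenyl]ethyl tetracontanoate | CCCCCCCCCCCCCCCCCCCCCCCCCCCCCCCCCCCCCCCC(=O)OCCc1ccc(OCc2ccccc2)cc1
A1 | alternative 1 | 2-(4-oxocyclohex-2-en-1-yl)ethyl tetracontanoate (racemic) | CCCCCCCCCCCCCCCCCCCCCCCCCCCCCCCCCCCCCCCC(=O)OCCC1CCC(=O)C=C1
A2 | alternative 1 | 4-oxobutyl tetracontanoate | CCCCCCCCCCCCCCCCCCCCCCCCCCCCCCCCCCCCCCCC(=O)OCCCC=O
A3 | alternative 1 | methyl vinyl ketone (but-3-en-2-one) | CC(=O)C=C
A4 | alternative 2 | 2-octacosanoylcyclododecanone (racemic, enolisable) | CCCCCCCCCCCCCCCCCCCCCCCCCCCC(=O)C1CCCCCCCCCCC1=O
A5 | alternative 2 | 4-(cyclododec-1-en-1-yl)morpholine | C1(=CCCCCCCCCCC1)N1CCOCC1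
A6 | alternative 2 | octacosanoyl chloride | CCCCCCCCCCCCCCCCCCCCCCCCCCCC(=O)Cl
A7 | alternative 2 | 13-oxotetracontanoic acid | CCCCCCCCCCCCCCCCCCCCCCCCCCCC(=O)CCCCCCCCCCCC(=O)O
A8 | alternative 3 | methyl tetracontanoate | CCCCCCCCCCCCCCCCCCCCCCCCCCCCCCCCCCCCCCCC(=O)OC
A9 | alternative 3 | docosanoic acid | CCCCCCCCCCCCCCCCCCCCCC(=O)O
A10 | alternative 3 | 20-methoxy-20-oxoicosanoic acid | COC(=O)CCCCCCCCCCCCCCCCCCC(=O)O
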